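**Plan**
- Retrosynthetic cuts: the three aryl O–CH3 bonds (protecting groups) and the two pyrone C5–CH3 bonds (from C5–I) go first. The key step then opens the O1–C6 bond of each pyrone. Behind it lie the two bonds between the ester alpha carbons and the ynone carbonyl carbons (ester enolate plus pent-2-ynal, then oxidation), the two ArCH2–CH2 bonds and the aryl–acyl bond.
- Enabling feature: in each 4-hydroxy-2-pyrone ring the enol-lactone edge O1–C6(Et)=C5 is the C4≡C5 triple bond of a tert-butyl 3-oxohept-4-ynoate. The ester carbonyl oxygen becomes O1, and C5 leaves the ring closure metalated, so it can take iodine and later methyl.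
- Forward order: the hexasubstituted benzene core is finished first, the two seven-carbon keto ester chains are grown on it, both pyrone rings are closed in one operation, and C5-methylation and O-demethylation follow.
- Stereochemistry: the target has no stereocentre. The stereocentres of 10 and 11 are left uncontrolled; oxidation erases the carbinol centres and ring aromatisation the rest.

Key step: step 5

Remark: pent-2-ynal is taken as a catalogue chemical, and compounds 10 and 11 are carried as mixtures of diastereomers (11 also of keto/enol tautomers) that converge in step 5.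

**Step 1**
Reactants: 1 1,3,5-trimethoxybenzene; 2 isobutyryl chloride
Product: 3 2-methyl-1-(2,4,6-trimethoxyphenyl)propan-1-one
Conditions: AlCl3 (1.1 equiv), CH2Cl2, 0 °C
Reagents that add atoms: none
Why: Friedel–Crafts acylation of a threefold activated arene with three equivalent free positions should stop at the mono-ketone, because the acyl group deactivates the ring and the low temperature spares the ortho methyl ethers.

**Step 2**
Reactants: 3 2-methyl-1-(2,4,6-trimethoxyphenyl)propan-1-one
Product: 4 1-[3,5-bis(bromomethyl)-2,4,6-trimethoxyphenyl]-2-methylpropan-1-one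
Conditions: (CH2O)n (3 equiv), 33% HBr in AcOH, AcOH, 45 °C
Reagents that add atoms: paraformaldehyde, as formaldehyde C=O; hydrogen bromide, Br
Why: Blanc-type bromomethylation should fill both remaining ring positions, each of which is ortho/para to three methoxy groups and only meta to the twisted acyl group, and no further position is left for over-reaction.

**Step 3**
Reactants: 4 1-[3,5-bis(bromomethyl)-2,4,6-trimethoxyphenyl]-2-methylpropan-1-one; 5 tert-butyl acetate
Product: 7 di-tert-butyl 3,3'-[5-(2-methylpropanoyl)-2,4,6-trimethoxy-1,3-phenylene]dipropanoate, via lithium enolate of tert-butyl acetate 6 (not isolated)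
Conditions: 5 (3.3 equiv), lithium diisopropylamide (3.0 equiv), THF, −78 °C; then 4, DMPU, −78 to −30 °C
Reagents that add atoms: none
Why: SN2 alkylation of a preformed lithium ester enolate by reactive benzylic bromides is standard, the crowded di-ortho-substituted aryl ketone should neither be attacked nor take part at this temperature, and the excess of enolate limits double alkylation of one acetate.

**Step 4**
Reactants: 7 di-tert-butyl 3,3'-[5-(2-methylpropanoyl)-2,4,6-trimethoxy-1,3-phenylene]dipropanoate; 8 pent-2-ynal
Product: 11 di-tert-butyl 2,2'-{[5-(2-methylpropanoyl)-2,4,6-trimethoxy-1,3-phenylene]bis(methylene)}bis(3-oxohept-4-ynoate) (mixture of diastereomers), via trilithium trienolate 9 (not isolated), via bis-aldol diol 10 (not isolated)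
Conditions: 8 (2.4 equiv), lithium diisopropylamide (3.3 equiv), THF, −78 °C (7 enolised first), AcOH quench; then crude 10, Dess–Martin periodinane (2.6 equiv), CH2Cl2, 0 °C to rt
Reagents that add atoms: none
Why: Aldol 1,2-addition of lithium ester enolates to an alk-2-ynal followed by Dess–Martin oxidation of the propargylic beta-hydroxy esters is a standard entry to tert-butyl 3-oxoalk-4-ynoates; the two unhindered ester enolates should consume the aldehyde at −78 °C before the tetrasubstituted, doubly ortho-flanked ketone enolate, which is reprotonated on quench, and the carbinol stereocentres are erased by the oxidation while the two alpha stereocentres need no control.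

**Step 5**
Reactants: 11 di-tert-butyl 2,2'-{[5-(2-methylpropanoyl)-2,4,6-trimethoxy-1,3-phenylene]bis(methylene)}bis(3-oxohept-4-ynoate)
Product: 12 3,3'-{[5-(2-methylpropanoyl)-2,4,6-trimethoxy-1,3-phenylene]bis(methylene)}bis(6-ethyl-4-hydroxy-5-iodo-2H-pyran-2-one)
Conditions: Ph3PAuNTf2 (10 mol%), N-iodosuccinimide (2.6 equiv), CH2Cl2, 0 °C to rt, dark; aq. Na2S2O3 work-up
Reagents that add atoms: N-iodosuccinimide, O=C1CCC(=O)N1I
Why: Proposed new method: the cationic monovalent gold complex binds each ynone triple bond, the carbonyl oxygen of the neighbouring tert-butyl ester adds anti to the metal at the beta carbon of the ynone (C5 of the heptynoate, the future pyrone C6) and so forms O1–C6, the tert-butyl oxocarbenium ion sheds isobutene, and the C5 vinylgold species is intercepted by N-iodosuccinimide so that C5–I is formed in place of C5–H. The closest known reaction types are the gold-catalysed cycloisomerisation of tert-butyl 3-oxoalk-4-ynoates to 4-hydroxy-2-pyrones and the iododeauration of vinylgold intermediates by N-iodosuccinimide, with the iodolactonisation of (Z)-2-en-4-ynoates to 5-iodo-2-pyrones as a metal-free relative; their union on a 2-substituted keto ester is the untested part. Both rings close in the 6-endo-dig mode and no stereocentre is created, so the diastereomers of 11 converge on one product. Two selectivities are needed: 6-endo over 5-exo attack, which the conjugate polarisation of the ynone and the soft pi-acid should secure, and iodination over protonation of the vinylgold species, which the acid-free medium and the excess of N-iodosuccinimide should favour. The arene is hexasubstituted, with its last position held by the deactivating acyl group, so no ring iodination can compete, and any reversible iodination at the keto ester alpha carbon (the future pyrone C3) should be undone by the thiosulfate work-up.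

**Step 6**
Reactants: 12 3,3'-{[5-(2-methylpropanoyl)-2,4,6-trimethoxy-1,3-phenylene]bis(methylene)}bis(6-ethyl-4-hydroxy-5-iodo-2H-pyran-2-one)
Product: 13 3,3'-{[5-(2-methylpropanoyl)-2,4,6-trimethoxy-1,3-phenylene]bis(methylene)}bis(6-ethyl-4-hydroxy-5-methyl-2H-pyran-2-one)
Conditions: trimethylboroxine (2 equiv), Pd(dppf)Cl2 (10 mol%), K2CO3 (6 equiv), 1,4-dioxane/H2O, 90 °C
Reagents that add atoms: trimethylboroxine, CB1OB(C)OB(C)O1
Why: Suzuki–Miyaura methylation of alpha-iodo-enone-type vinyl iodides is well established, oxidative addition into C5–I is fast, the acidic pyrone hydroxyls travel as potassium salts, and the aryl ethers and the hindered ketone are inert.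

**Step 7**
Reactants: 13 3,3'-{[5-(2-methylpropanoyl)-2,4,6-trimethoxy-1,3-phenylene]bis(methylene)}bis(6-ethyl-4-hydroxy-5-methyl-2H-pyran-2-one)
Product: 14 3,3'-{[2,4,6-trihydroxy-5-(2-methylpropanoyl)-1,3-phenylene]bis(methylene)}bis(6-ethyl-4-hydroxy-5-methyl-2H-pyran-2-one) (CNP0277086.0)
Conditions: BBr3 (10 equiv), CH2Cl2, −78 °C to rt; then H2O, 0 °C
Reagents that add atoms: none
Why: Lewis-acid cleavage of aryl methyl ethers with BBr3 should remove all three groups, since the two ethers ortho to the ketone are activated by chelation and the third is twisted out of conjugation by its two benzylic neighbours, while the pyrone hydroxyls are only borylated and return on hydrolysis.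

**Compound list**
1 | 1,3,5-trimethoxybenzene | COc1cc(OC)cc(OC)c1 | starting material
2 | isobutyryl chloride (2-methylpropanoyl chloride) | CC(C)C(=O)Cl | starting material
3 | 2-methyl-1-(2,4,6-trimethoxyphenyl)propan-1-one | CC(C)C(=O)c1c(OC)cc(OC)cc1OC | intermediate
4 | 1-[3,5-bis(bromomethyl)-2,4,6-trimethoxyphenyl]-2-methylpropan-1-one | CC(C)C(=O)c1c(OC)c(CBr)c(OC)c(CBr)c1OC | intermediate
5 | tert-butyl acetate | CC(=O)OC(C)(C)C | starting material
6 | lithium enolate of tert-butyl acetate (not isolated) | [Li]OC(=C)OC(C)(C)C | intermediate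
7 | di-tert-butyl 3,3'-[5-(2-methylpropanoyl)-2,4,6-trimethoxy-1,3-phenylene]dipropanoate | CC(C)C(=O)c1c(OC)c(CCC(=O)OC(C)(C)C)c(OC)c(CCC(=O)OC(C)(C)C)c1OC | intermediate
8 | pent-2-ynal | CCC#CC=O | starting material
9 | trilithium trienolate of 7, two ester enolates and the aryl ketone enolate (not isolated) | CC(C)=C(O[Li])c1c(OC)c(CC=C(O[Li])OC(C)(C)C)c(OC)c(CC=C(O[Li])OC(C)(C)C)c1OC | intermediate
10 | di-tert-butyl 2,2'-{[5-(2-methylpropanoyl)-2,4,6-trimethoxy-1,3-phenylene]bis(methylene)}bis(3-hydroxyhept-4-ynoate), mixture of diastereomers (not isolated) | CCC#CC(O)C(Cc1c(OC)c(CC(C(=O)OC(C)(C)C)C(O)C#CCC)c(OC)c(C(=O)C(C)C)c1OC)C(=O)OC(C)(C)C | intermediate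
11 | di-tert-butyl 2,2'-{[5-(2-methylpropanoyl)-2,4,6-trimethoxy-1,3-phenylene]bis(methylene)}bis(3-oxohept-4-ynoate), mixture of diastereomers | CCC#CC(=O)C(Cc1c(OC)c(CC(C(=O)OC(C)(C)C)C(=O)C#CCC)c(OC)c(C(=O)C(C)C)c1OC)C(=O)OC(C)(C)C | intermediate
12 | 3,3'-{[5-(2-methylpropanoyl)-2,4,6-trimethoxy-1,3-phenylene]bis(methylene)}bis(6-ethyl-4-hydroxy-5-iodo-2H-pyran-2-one) | CCc1oc(=O)c(Cc2c(OC)c(Cc3c(O)c(I)c(CC)oc3=O)c(OC)c(C(=O)C(C)C)c2OC)c(O)c1I | intermediate
13 | 3,3'-{[5-(2-methylpropanoyl)-2,4,6-trimethoxy-1,3-phenylene]bis(methylene)}bis(6-ethyl-4-hydroxy-5-methyl-2H-pyran-2-one) | CCc1oc(=O)c(Cc2c(OC)c(Cc3c(O)c(C)c(CC)oc3=O)c(OC)c(C(=O)C(C)C)c2OC)c(O)c1C | intermediate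
14 | 3,3'-{[2,4,6-trihydroxy-5-(2-methylpropanoyl)-1,3-phenylene]bis(methylene)}bis(6-ethyl-4-hydroxy-5-methyl-2H-pyran-2-one), CNP0277086.0 | CCc1oc(=O)c(Cc2c(O)c(Cc3c(O)c(C)c(CC)oc3=O)c(O)c(C(=O)C(C)C)c2O)c(O)c1C | target

**Totals and risks**
Total step count: 7. Longest linear sequence: 7 steps (steps 1 to 7; the route is fully linear).

Most likely to fail, first: step 5. Protonation of the vinylgold intermediate may outrun iodine transfer, 5-exo closure may intrude, or iodination at the keto ester alpha carbon may stall the cyclisation. The fallback uses known chemistry only and brings the pyrone rings in ready-made; it sets out from dibromide 4 and comes back at 13, before step 7. Oxidation of 4 with N-methylmorpholine N-oxide in MeCN (Kornblum-type) should give 5-(2-methylpropanoyl)-2,4,6-trimethoxybenzene-1,3-dicarbaldehyde F1. In parallel, the dianion of commercial methyl 3-oxopentanoate (NaH, then n-butyllithium, THF, 0 °C) is acylated at C4 with N-methoxy-N-methylpropanamide to methyl 4-methyl-3,5-dioxoheptanoate F2, which DBU in hot toluene lactonises to 6-ethyl-4-hydroxy-5-methyl-2H-pyran-2-one F3. A twofold Knoevenagel condensation of F1 with F3, run with a Hantzsch ester and L-proline so that each arylidene intermediate is reduced as it forms (reductive C3-alkylation), would then give 13.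

Second: step 4. Competing aldol addition of the aryl ketone enolate, an incomplete second addition, or over-oxidation at the keto ester alpha carbon may erode the bis-keto ester. The fallback reverses the order of bond formation so that no strong base meets the aryl ketone; it sets out from dibromide 4, enolate 6 and aldehyde 8 and comes back at 11. Enolate 6 (THF, −78 °C) adds to 8 to give racemic tert-butyl 3-hydroxyhept-4-ynoate F4, and Dess–Martin oxidation gives tert-butyl 3-oxohept-4-ynoate F5. The fully formed sodium enolate of this keto ester (NaH, THF/DMF, 0 °C) is then C-benzylated twice by 4.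

Third: step 6. Protodeiodination or sluggish transmetalation on the anionic pyronates may leave one or both C5 positions unmethylated. The fallback masks the acidic hydroxyls and changes the coupling partner; it sets out from 12 and comes back at 13. Silylation (TBSCl, imidazole, DMF) should give the bis(tert-butyldimethylsilyl) ether of 12 F6. Negishi coupling with MeZnCl and Pd(P(t-Bu)3)2 in THF then gives the bis(tert-butyldimethylsilyl) ether of 13 F7, which dilute HCl in aqueous THF desilylates to 13.

**Further compounds**
F1 | step 5 | 5-(2-methylpropanoyl)-2,4,6-trimethoxybenzene-1,3-dicarbaldehyde | CC(C)C(=O)c1c(OC)c(C=O)c(OC)c(C=O)c1OC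
F2 | step 5 | methyl 4-methyl-3,5-dioxoheptanoate | CCC(=O)C(C)C(=O)CC(=O)OC
F3 | step 5 | 6-ethyl-4-hydroxy-5-methyl-2H-pyran-2-one | CCc1oc(=O)cc(O)c1C
F4 | step 4 | tert-butyl 3-hydroxyhept-4-ynoate (racemic) | CCC#CC(O)CC(=O)OC(C)(C)C
F5 | step 4 | tert-butyl 3-oxohept-4-ynoate | CCC#CC(=O)CC(=O)OC(C)(C)C
F6 | step 6 | bis(tert-butyldimethylsilyl) ether of 12 | CCc1oc(=O)c(Cc2c(OC)c(Cc3c(O[Si](C)(C)C(C)(C)C)c(I)c(CC)oc3=O)c(OC)c(C(=O)C(C)C)c2OC)c(O[Si](C)(C)C(C)(C)C)c1I
F7 | step 6 | bis(tert-butyldimethylsilyl) ether of 13 | CCc1oc(=O)c(Cc2c(OC)c(Cc3c(O[Si](C)(C)C(C)(C)C)c(C)c(CC)oc3=O)c(OC)c(C(=O)C(C)C)c2OC)c(O[Si](C)(C)C(C)(C)C)c1C
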